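At early times the two earlier runs reached the same stage on very different dates: maple held 12.1% left-handed product at 0.625 d, and larch held 12.7% at 8.00 d. Comparing them there spared me any correction for how far each flask had gone. With one partner used per product, the partner's charge left room for 30.0%, and maple levelled at 29.1%, so I took partner as the limiting reagent.

all flasks: free catalyst 1 mol%
- maple: left-handed substrate 1 M; right-handed substrate 1 M; partner 0.60 equiv; added ligand 11 mM; run made earlier
- larch: left-handed substrate 1 M; right-handed substrate 1 M; partner 0.60 equiv; added ligand 95 mM; run made earlier
- Sunday's: left-handed substrate 1.0 M; right-handed substrate 1.0 M; partner 0.600 equiv; added ligand 8.0 mM; time 15 d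
- Monday's: left-handed substrate 1.0 M; right-handed substrate 1.0 M; partner 0.600 equiv; added ligand 15 mM; time 15 d
- Wednesday's: left-handed substrate 1.0 M; right-handed substrate 1.0 M; partner 0.600 equiv; added ligand 30 mM; time 15 d
- Saturday's: left-handed substrate 1.0 M; right-handed substrate 1.0 M; partner 0.600 equiv; added ligand 60 mM; time 15 d

| run | time / d | left-handed product / % | left-handed substrate / % |
|---|---|---|---|
| maple | 0.625 | 12.1 | 37.8 |
| maple | 1.25 | 19.2 | 30.2 |
| maple | 3.00 | 26.0 | 23.0 |
| maple | 8.00 | 29.1 | 20.4 |
| larch | 1.04 | 2.9 | 48.3 |
| larch | 2.50 | 5.2 | 45.1 |
| larch | 5.00 | 9.2 | 40.9 |
| larch | 8.00 | 12.7 | 36.6 |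

(scatter of a reading: 0.5 percentage points)

- free catalyst is single-handed; left-handed substrate and right-handed substrate are mirror images of each other, charged as a racemate, each of them at the stated concentration
- a step back or a flat step of under half a point counts as no turn
- "hardly changes" means that all values lie within two and a half points (for a concentration: within two and a half percent of the largest)

* amount of left-handed product at the end, in percent of the left-handed substrate and right-handed substrate together charged for Sunday's, Monday's, Wednesday's, Saturday's, in this order
* the shape of the row from first to last (rises all the way / falls all the way / falls, then rises / rises, then falls / hardly changes)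

To whoever took over the bench: Sunday's, Monday's, Wednesday's and Saturday's differed in c(added ligand), from 8.0 mM to 60 mM, and were to be read at 15 d. I treated partner as falling exponentially, a pseudo-first-order clock: the logarithm of room over room minus product, divided by time. That gave 0.826 d⁻¹ for maple and 0.0688 d⁻¹ for larch. In logarithms, the clock lost 1.15 powers of ten for each power of ten of c(added ligand); this is the ligand slope, powers of ten of clock lost per power of ten of ligand.

On that slope Saturday's clock came to 0.117 d⁻¹, so I expected 17.3% of its partner left and 24.8% product. For Wednesday's I expected 2.03% of its partner left. I asked my successor to add no further ligand to these flasks: larch's clock ran slower than maple's with more ligand in it.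

The forecast gave 29.8%, 29.7%, 27.9% and 22.8%, a row that falls all the way, holding that “the ligand sequesters catalyst, leaving free catalyst as the active species”. Its Saturday's value lay below mine.

The flasks gave 29.2%, 29.2%, 28.9% and 25.0%: the row falls all the way, as forecast.

    free catalyst + added ligand ⇌ idle complex, settled at all times (K = 610 M⁻¹)
    partner + catalyst intermediate B → free catalyst + right-handed product (k = 4.60 × 10⁻⁴ M⁻¹ s⁻¹)
    partner + catalyst intermediate A → free catalyst + left-handed product (k = 0.00880 M⁻¹ s⁻¹)
    free catalyst + right-handed substrate ⇌ catalyst intermediate B (K = 0.300 M⁻¹, k = 0.0480 M⁻¹ s⁻¹)
    free catalyst + left-handed substrate ⇌ catalyst intermediate A (K = 1.50 M⁻¹, k = 0.00400 M⁻¹ s⁻¹)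

At 15.0 d Saturday's still held 14% of its partner, against the 17.3% from the ligand slope, and Wednesday's held 1.0% against 2.03%. Saturday's was late rather than stopped, with 29.2% left-handed product at 150 d. The drop of 4.1 percentage points from Sunday's to Saturday's was due in part to the tying up of free catalyst with added ligand as idle complex, which held 94.3% of the catalyst in Saturday's at 15.0 d: without that binding the change between the two flasks was 0 points.

The numbers in the tables are calculated with made-up constants; scatter was added.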